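Lettering the rings A to F from the 2,4,6-trihydroxyphenoxy end, rings A, C and E each carry OH, O-aryl and OH on three adjacent carbons with a further oxygen para to the ether carbon. Such a 2-aryloxyphloroglucinol is an isomer of a 4-oxy-6-(aryloxymethyl)-2-pyrone, so each of these rings is disconnected between its ether-bearing carbon and one neighbouring C–OH carbon. A single base-induced operation on tris-pyrone 16 should join every exocyclic OCH2 carbon to its lactone carbonyl carbon, closing rings A, C and E and creating the three doubly ortho-hydroxylated diaryl ethers at once. Precursor 16 strings the purchased methylated rings B, D and F together through ArO–CH2 ethers and C4–OAr vinylogous ester links.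

Key step: step 13

Remark: the target has no stereocentre and no configurationally stable axis, so no step has to control configuration; methyl ethers are the only protecting groups.

Step 1
Reactants: 1 4-hydroxy-6-methyl-2H-pyran-2-one (triacetic acid lactone)
Product: 2 4-methoxy-6-methyl-2H-pyran-2-one
Conditions: Me2SO4, K2CO3, acetone, reflux
Reagents that add atoms: dimethyl sulfate COS(=O)(=O)OC
Why: Williamson-type O-methylation of the acidic vinylogous carboxylic acid at C4–OH, a standard transformation of this lactone in which the hard electrophile and carbonate favour oxygen over C3.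

Step 2
Reactants: 2 4-methoxy-6-methyl-2H-pyran-2-one
Product: 3 6-(bromomethyl)-4-methoxy-2H-pyran-2-one
Conditions: NBS, AIBN (cat.), PhCF3, 85 °C
Reagents that add atoms: N-bromosuccinimide O=C1CCC(=O)N1Br
Why: Wohl–Ziegler radical bromination, the 6-methyl group being allylic to C5=C6 and its radical delocalised over the pyrone, so that it should react in preference to the ring under non-polar radical conditions.

Step 3
Reactants: 1 4-hydroxy-6-methyl-2H-pyran-2-one
Product: 4 4-chloro-6-methyl-2H-pyran-2-one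
Conditions: POCl3, Et3N, 90 °C
Reagents that add atoms: phosphoryl chloride O=P(Cl)(Cl)Cl
Why: deoxychlorination of a vinylogous acid by O-phosphorylation of the C4 hydroxyl and addition–elimination of chloride at C4, as in the conversion of 4-hydroxycoumarins into 4-chlorocoumarins.

Step 4
Reactants: 4 4-chloro-6-methyl-2H-pyran-2-one
Product: 5 6-(bromomethyl)-4-chloro-2H-pyran-2-one
Conditions: NBS, AIBN (cat.), PhCF3, 85 °C
Reagents that add atoms: N-bromosuccinimide O=C1CCC(=O)N1Br
Why: Wohl–Ziegler bromination as in step 2; the C4 chloride, unlike an enol ether, does not invite electrophilic bromination of the ring.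

Step 5
Reactants: 6 2,6-dimethoxy-1,4-benzoquinone
Product: 7 2,6-dimethoxybenzene-1,4-diol (2,6-dimethoxyhydroquinone)
Conditions: Na2S2O4, EtOAc–H2O, rt, argon
Reagents that add atoms: none
Why: two-electron reduction of a 1,4-benzoquinone to its hydroquinone by dithionite in a two-phase system, the product being kept under argon because it reoxidises readily.

Step 6
Reactants: 7 2,6-dimethoxybenzene-1,4-diol, 3 6-(bromomethyl)-4-methoxy-2H-pyran-2-one
Product: 8 6-[(4-hydroxy-3,5-dimethoxyphenoxy)methyl]-4-methoxy-2H-pyran-2-one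
Conditions: K2CO3 (1.0 equiv), 7 (1.3 equiv), degassed DMF, 0 °C → rt, argon
Reagents that add atoms: none
Why: Williamson ether synthesis with one equivalent of base, in which the C4 hydroxyl (meta to both methoxy groups, unhindered) is the more acidic and accessible one while the C1 hydroxyl is flanked by two methoxy groups, so the bromide should be taken up at C4–O only.

Step 7
Reactants: 9 3,4,5-trimethoxyphenol, 5 6-(bromomethyl)-4-chloro-2H-pyran-2-one
Product: 10 4-chloro-6-[(3,4,5-trimethoxyphenoxy)methyl]-2H-pyran-2-one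
Conditions: K2CO3, acetone, 0 °C, phenol added slowly to 5 (1.1 equiv)
Reagents that add atoms: none
Why: Williamson SN2 displacement at the primary allylic-type bromide, which at 0 °C with a carbonate base should be much faster than addition–elimination at C4, so the C4 chloride is kept for step 12.

Step 8
Reactants: 9 3,4,5-trimethoxyphenol
Product: 11 6-hydroxy-2,3,4-trimethoxybenzaldehyde
Conditions: MgCl2, Et3N, (CH2O)n, MeCN, reflux
Reagents that add atoms: paraformaldehyde (as formaldehyde) C=O
Why: magnesium phenoxide-directed ortho-formylation (Casnati–Skattebøl reaction), in which the chelated phenoxide delivers formaldehyde to an ortho carbon (the two are equivalent) and a second formaldehyde oxidises the benzylic alkoxide to the aldehyde.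

Step 9
Reactants: 11 6-hydroxy-2,3,4-trimethoxybenzaldehyde, 5 6-(bromomethyl)-4-chloro-2H-pyran-2-one
Product: 12 6-[(4-chloro-2-oxo-2H-pyran-6-yl)methoxy]-2,3,4-trimethoxybenzaldehyde
Conditions: K2CO3, acetone, rt
Reagents that add atoms: none
Why: Williamson SN2 alkylation of the salicylaldehyde-type phenoxide at the bromomethyl group; this weakly nucleophilic phenoxide should leave the C4 chloride alone at ambient temperature, and the formyl group masks the hindered ring D hydroxyl.

Step 10
Reactants: 12 6-[(4-chloro-2-oxo-2H-pyran-6-yl)methoxy]-2,3,4-trimethoxybenzaldehyde, 8 6-[(4-hydroxy-3,5-dimethoxyphenoxy)methyl]-4-methoxy-2H-pyran-2-one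
Product: 13 6-{[4-(2,6-dimethoxy-4-[(4-methoxy-2-oxo-2H-pyran-6-yl)methoxy]phenoxy)-2-oxo-2H-pyran-6-yl]methoxy}-2,3,4-trimethoxybenzaldehyde
Conditions: K2CO3, DMF, 0 °C → rt
Reagents that add atoms: none
Why: addition–elimination (vinylogous acyl substitution) of the doubly ortho-methoxylated phenoxide of 8 at C4 of the 4-chloro-2-pyrone, a known reactivity of 4-halo-2-pyrones toward phenoxides that places little steric demand on the nucleophile; mild base at ambient temperature should avoid aldol closure of the OCH2 group onto the neighbouring formyl group.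

Step 11
Reactants: 13 6-{[4-(2,6-dimethoxy-4-[(4-methoxy-2-oxo-2H-pyran-6-yl)methoxy]phenoxy)-2-oxo-2H-pyran-6-yl]methoxy}-2,3,4-trimethoxybenzaldehyde
Product: 15 ring D phenol carrying the ring C and ring A pyrones (13 with OH in place of CHO), via aryl formate 14 (not isolated)
Conditions: mCPBA, CH2Cl2, 0 °C → rt; then aq. KHCO3, THF, rt
Reagents that add atoms: 3-chloroperoxybenzoic acid OOC(=O)c1cccc(Cl)c1
Why: Baeyer–Villiger (Dakin-type) oxidation of an electron-rich benzaldehyde in which the tetra-oxygenated aryl group migrates to give formate 14, hydrolysed by aqueous hydrogencarbonate, a medium free of alkoxide so that the C4–OAr vinylogous ester and the lactones should survive.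

Step 12
Reactants: 15 ring D phenol carrying the ring C and ring A pyrones, 10 4-chloro-6-[(3,4,5-trimethoxyphenoxy)methyl]-2H-pyran-2-one
Product: 16 tris-pyrone 4-[6-({4-[2,6-dimethoxy-4-((4-methoxy-2-oxo-2H-pyran-6-yl)methoxy)phenoxy]-2-oxo-2H-pyran-6-yl}methoxy)-2,3,4-trimethoxyphenoxy]-6-[(3,4,5-trimethoxyphenoxy)methyl]-2H-pyran-2-one
Conditions: Cs2CO3, MeCN, rt → 40 °C
Reagents that add atoms: none
Why: addition–elimination of the hindered ring D phenoxide at C4 of chloropyrone 10 as in step 10; chloride is a far better leaving group than the aryloxide and methoxide on the two pyrones already present, so exchange there should not compete.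

Step 13
Reactants: 16 tris-pyrone
Product: 18 nona-O-methyl hexamer with six free hydroxyls on rings A and C and E, via tripotassium trianion 17 (not isolated)
Conditions: KN(SiMe3)2 (10 equiv), THF (0.005 M), 16 added slowly at −78 °C, then → 40 °C; AcOH, 0 °C, argon
Reagents that add atoms: none
Why: Proposed new method: the amide base removes one proton from each ArO–CH2 group at C6 (the known acidic site of 6-methyl-2-pyrones) to give trianion 17, and on warming each pyranolate should open by E1cB loss of the ring oxygen O1 from C2 to a ketene carrying a Z-configured oxido-diene, whose aryloxy-bearing terminus bonds to the ketene carbon and, after loss of the remaining proton, aromatises irreversibly to a resorcinolate. The closest known reaction types are the base-mediated rearrangement of 4-methoxy-6-methyl-2-pyrone to 5-methoxyresorcinol and the six-electron electrocyclisation of dienylketenes used in benzannulations. Rings A, C and E each close by a thermal 6π-electrocyclisation, equivalently a 6-(enolexo)-exo-dig C-acylation of the enolate by the ketene, the cis geometry of the central C4=C5 bond being inherited from the pyrone ring. No stereocentre is formed. The step needs C-acylation by the exocyclic carbon to win over attack on the C4–OAr vinylogous ester links, in particular Truce–Smiles-type addition of the ring C pyrone carbanion to C4 of the ring E pyrone across ring D. Inverse addition to an excess of non-nucleophilic base at high dilution should secure this by holding all three pyrones as electron-rich anions that are no longer electrophiles, and regiochemistry is fixed because only the exocyclic carbon can form a six-membered ring with C2.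

Step 14
Reactants: 18 nona-O-methyl hexamer
Product: 19 CNP0175585.0
Conditions: BBr3 (30 equiv), CH2Cl2, −78 °C → rt, argon; then degassed MeOH–H2O, 0 °C
Reagents that add atoms: none
Why: Lewis acid-mediated cleavage of the nine aryl methyl ethers (BBr3 demethylation), bromide attacking each boron-complexed methyl group while the diaryl ether bonds offer no SN2 carbon; air is excluded because the polyphenol is easily oxidised.

Compound list
1 | 4-hydroxy-6-methyl-2H-pyran-2-one (triacetic acid lactone) | CC1=CC(O)=CC(=O)O1 | starting material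
2 | 4-methoxy-6-methyl-2H-pyran-2-one | CC1=CC(OC)=CC(=O)O1 | intermediate
3 | 6-(bromomethyl)-4-methoxy-2H-pyran-2-one (ring A precursor) | BrCC1=CC(OC)=CC(=O)O1 | intermediate
4 | 4-chloro-6-methyl-2H-pyran-2-one | CC1=CC(Cl)=CC(=O)O1 | intermediate
5 | 6-(bromomethyl)-4-chloro-2H-pyran-2-one (linchpin for rings C and E) | BrCC1=CC(Cl)=CC(=O)O1 | intermediate
6 | 2,6-dimethoxy-1,4-benzoquinone | COC1=CC(=O)C=C(OC)C1=O | starting material
7 | 2,6-dimethoxybenzene-1,4-diol (ring B) | COc1cc(O)cc(OC)c1O | intermediate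
8 | 6-[(4-hydroxy-3,5-dimethoxyphenoxy)methyl]-4-methoxy-2H-pyran-2-one (ring B phenol with the ring A pyrone) | COc1cc(OCC2=CC(OC)=CC(=O)O2)cc(OC)c1O | intermediate
9 | 3,4,5-trimethoxyphenol (ring F and source of ring D) | COc1cc(O)cc(OC)c1OC | starting material
10 | 4-chloro-6-[(3,4,5-trimethoxyphenoxy)methyl]-2H-pyran-2-one (ring E pyrone with ring F) | COc1cc(OCC2=CC(Cl)=CC(=O)O2)cc(OC)c1OC | intermediate
11 | 6-hydroxy-2,3,4-trimethoxybenzaldehyde (ring D) | O=Cc1c(O)cc(OC)c(OC)c1OC | intermediate
12 | 6-[(4-chloro-2-oxo-2H-pyran-6-yl)methoxy]-2,3,4-trimethoxybenzaldehyde | O=Cc1c(OCC2=CC(Cl)=CC(=O)O2)cc(OC)c(OC)c1OC | intermediate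
13 | 6-{[4-(2,6-dimethoxy-4-[(4-methoxy-2-oxo-2H-pyran-6-yl)methoxy]phenoxy)-2-oxo-2H-pyran-6-yl]methoxy}-2,3,4-trimethoxybenzaldehyde | O=Cc1c(OCC2=CC(Oc3c(OC)cc(OCC4=CC(OC)=CC(=O)O4)cc3OC)=CC(=O)O2)cc(OC)c(OC)c1OC | intermediate
14 | aryl formate of 15 (formed in the flask, not isolated) | O=COc1c(OCC2=CC(Oc3c(OC)cc(OCC4=CC(OC)=CC(=O)O4)cc3OC)=CC(=O)O2)cc(OC)c(OC)c1OC | intermediate
15 | 4-(2,6-dimethoxy-4-[(4-methoxy-2-oxo-2H-pyran-6-yl)methoxy]phenoxy)-6-[(2-hydroxy-3,4,5-trimethoxyphenoxy)methyl]-2H-pyran-2-one (ring D phenol) | Oc1c(OCC2=CC(Oc3c(OC)cc(OCC4=CC(OC)=CC(=O)O4)cc3OC)=CC(=O)O2)cc(OC)c(OC)c1OC | intermediate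
16 | tris-pyrone (rings B, D, F joined through three 2-pyrones) | COc1cc(OCC2=CC(Oc3c(OCC4=CC(Oc5c(OC)cc(OCC6=CC(OC)=CC(=O)O6)cc5OC)=CC(=O)O4)cc(OC)c(OC)c3OC)=CC(=O)O2)cc(OC)c1OC | intermediate
17 | tripotassium trianion of 16, deprotonated at the three OCH2 carbons (formed in the flask, not isolated) | COc1cc(O[CH-]C2=CC(Oc3c(O[CH-]C4=CC(Oc5c(OC)cc(O[CH-]C6=CC(OC)=CC(=O)O6)cc5OC)=CC(=O)O4)cc(OC)c(OC)c3OC)=CC(=O)O2)cc(OC)c1OC.[K+].[K+].[K+] | intermediate
18 | nona-O-methyl hexamer (methyl ethers at C4–O of ring A, both oxygens of ring B, three of ring D, three of ring F; free OH on both carbons flanking the ether carbon of rings A, C, E) | COc1cc(Oc2c(O)cc(Oc3c(Oc4c(O)cc(Oc5c(OC)cc(Oc6c(O)cc(OC)cc6O)cc5OC)cc4O)cc(OC)c(OC)c3OC)cc2O)cc(OC)c1OC | intermediate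
19 | CNP0175585.0, 2-[3,5-dihydroxy-4-(3,5-dihydroxy-4-{3,4,5-trihydroxy-2-[3,5-dihydroxy-4-(3,4,5-trihydroxyphenoxy)phenoxy]phenoxy}phenoxy)phenoxy]benzene-1,3,5-triol | Oc1cc(O)c(Oc2cc(O)c(Oc3cc(O)c(Oc4cc(O)c(O)c(O)c4Oc4cc(O)c(Oc5cc(O)c(O)c(O)c5)c(O)c4)c(O)c3)c(O)c2)c(O)c1 | target

Total step count: 14.
Longest linear sequence: 8 steps (1 → 4 → 5 → 12 → 13 → 15 → 16 → 18 → 19; steps 3, 4, 9, 10, 11, 12, 13, 14).

Steps most likely to fail

Step 13 (key step). The pyranolates may not open to the ketenes before the anions attack the C4–OAr links, so that the chain is cut or rearranged, and any shortfall is multiplied by three. The fallback uses only Ullmann ether synthesis and Baeyer–Villiger oxidation; it sets out from 9 and comes back at 19.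
- Ring E: 9 and 4-bromo-3,5-dimethoxybenzaldehyde (CuI, picolinic acid, K3PO4, DMSO, 90 °C) should give 3,5-dimethoxy-4-(3,4,5-trimethoxyphenoxy)benzaldehyde F1. mCPBA converts it into 3,5-dimethoxy-4-(3,4,5-trimethoxyphenoxy)phenyl formate F2, and KOH in aqueous methanol cleaves this to 3,5-dimethoxy-4-(3,4,5-trimethoxyphenoxy)phenol F3.
- Ring D: the same three operations with 2-bromo-3,4,5-trimethoxybenzaldehyde give the rings D to F aldehyde F4, the rings D to F formate F5 and the rings D to F phenol F6.
- Ring C: a round with 4-bromo-3,5-dimethoxybenzaldehyde gives the rings C to F aldehyde F7, the rings C to F formate F8 and the rings C to F phenol F9.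
- Ring B: a second round with the same bromide gives the rings B to F aldehyde F10, the rings B to F formate F11 and the rings B to F phenol F12.
- Ring A and end: Ullmann coupling of F12 with 2-bromo-1,3,5-trimethoxybenzene gives the pentadeca-O-methyl ether of the target F13, and BBr3 (CH2Cl2, −78 °C → rt) cleaves all fifteen methyl ethers to 19.
- Each hindered ether is made here from an unhindered phenol and a doubly ortho-substituted aryl bromide, activated in four of the five cases by a formyl group that is then turned into the next phenol.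

Step 7. The phenoxide may also attack C4 of 5 by addition–elimination, which would cost the chloride or arylate the pyrone twice. The fallback sets out from 9 and comes back at 10.
- 9 and methyl bromoacetate (K2CO3, acetone) should give methyl (3,4,5-trimethoxyphenoxy)acetate F14.
- Claisen acylation of the dianion of methyl acetoacetate (NaH, then n-BuLi, THF, 0 °C) with F14 gives methyl 3,5-dioxo-6-(3,4,5-trimethoxyphenoxy)hexanoate F15.
- Lactonisation (DBU, toluene, reflux) gives 4-hydroxy-6-[(3,4,5-trimethoxyphenoxy)methyl]-2H-pyran-2-one F16.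
- POCl3 and Et3N, as in step 3, turn the C4 hydroxyl into the chloride of 10. The ArO–CH2 bond is thus in place before any leaving group exists at C4.

Step 10. Attack of the crowded phenoxide at C4 may be slow enough for base-induced aldol condensation of the pyrone OCH2 group with the adjacent formyl group (closure to a benzofuran) to take over. The fallback sets out from 5, uses 8 and 11, and comes back at 13.
- Solvolysis of the bromide of 5 (CaCO3, H2O–dioxane, 80 °C) should give 4-chloro-6-(hydroxymethyl)-2H-pyran-2-one F17.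
- Addition–elimination of the phenoxide of 8 at C4 of F17 (K2CO3, DMF, rt) gives 4-{2,6-dimethoxy-4-[(4-methoxy-2-oxo-2H-pyran-6-yl)methoxy]phenoxy}-6-(hydroxymethyl)-2H-pyran-2-one F18.
- Mitsunobu etherification of F18 with phenol 11 (PPh3, DIAD, THF, 0 °C → rt) gives 13. The formyl-bearing aryloxymethyl pyrone is then formed under neutral conditions and never meets base.

Further compounds
F1 | step 13 | 3,5-dimethoxy-4-(3,4,5-trimethoxyphenoxy)benzaldehyde | COc1cc(Oc2c(OC)cc(C=O)cc2OC)cc(OC)c1OC
F2 | step 13 | 3,5-dimethoxy-4-(3,4,5-trimethoxyphenoxy)phenyl formate | COc1cc(Oc2c(OC)cc(OC=O)cc2OC)cc(OC)c1OC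
F3 | step 13 | 3,5-dimethoxy-4-(3,4,5-trimethoxyphenoxy)phenol | COc1cc(Oc2c(OC)cc(O)cc2OC)cc(OC)c1OC
F4 | step 13 | rings D to F aldehyde, 2-[3,5-dimethoxy-4-(3,4,5-trimethoxyphenoxy)phenoxy]-3,4,5-trimethoxybenzaldehyde | COc1cc(Oc2c(OC)cc(Oc3c(C=O)cc(OC)c(OC)c3OC)cc2OC)cc(OC)c1OC
F5 | step 13 | rings D to F formate, 2-[3,5-dimethoxy-4-(3,4,5-trimethoxyphenoxy)phenoxy]-3,4,5-trimethoxyphenyl formate | COc1cc(Oc2c(OC)cc(Oc3c(OC=O)cc(OC)c(OC)c3OC)cc2OC)cc(OC)c1OC
F6 | step 13 | rings D to F phenol, 2-[3,5-dimethoxy-4-(3,4,5-trimethoxyphenoxy)phenoxy]-3,4,5-trimethoxyphenol | COc1cc(Oc2c(OC)cc(Oc3c(O)cc(OC)c(OC)c3OC)cc2OC)cc(OC)c1OC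
F7 | step 13 | rings C to F aldehyde, 4-{2-[3,5-dimethoxy-4-(3,4,5-trimethoxyphenoxy)phenoxy]-3,4,5-trimethoxyphenoxy}-3,5-dimethoxybenzaldehyde | COc1cc(Oc2c(OC)cc(Oc3c(Oc4c(OC)cc(C=O)cc4OC)cc(OC)c(OC)c3OC)cc2OC)cc(OC)c1OC
F8 | step 13 | rings C to F formate | COc1cc(Oc2c(OC)cc(Oc3c(Oc4c(OC)cc(OC=O)cc4OC)cc(OC)c(OC)c3OC)cc2OC)cc(OC)c1OC
F9 | step 13 | rings C to F phenol | COc1cc(Oc2c(OC)cc(Oc3c(Oc4c(OC)cc(O)cc4OC)cc(OC)c(OC)c3OC)cc2OC)cc(OC)c1OC
F10 | step 13 | rings B to F aldehyde | COc1cc(Oc2c(OC)cc(Oc3c(Oc4c(OC)cc(Oc5c(OC)cc(C=O)cc5OC)cc4OC)cc(OC)c(OC)c3OC)cc2OC)cc(OC)c1OC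
F11 | step 13 | rings B to F formate | COc1cc(Oc2c(OC)cc(Oc3c(Oc4c(OC)cc(Oc5c(OC)cc(OC=O)cc5OC)cc4OC)cc(OC)c(OC)c3OC)cc2OC)cc(OC)c1OC
F12 | step 13 | rings B to F phenol | COc1cc(Oc2c(OC)cc(Oc3c(Oc4c(OC)cc(Oc5c(OC)cc(O)cc5OC)cc4OC)cc(OC)c(OC)c3OC)cc2OC)cc(OC)c1OC
F13 | step 13 | pentadeca-O-methyl ether of the target | COc1cc(Oc2c(OC)cc(Oc3c(Oc4c(OC)cc(Oc5c(OC)cc(Oc6c(OC)cc(OC)cc6OC)cc5OC)cc4OC)cc(OC)c(OC)c3OC)cc2OC)cc(OC)c1OC
F14 | step 7 | methyl (3,4,5-trimethoxyphenoxy)acetate | COC(=O)COc1cc(OC)c(OC)c(OC)c1
F15 | step 7 | methyl 3,5-dioxo-6-(3,4,5-trimethoxyphenoxy)hexanoate | COC(=O)CC(=O)CC(=O)COc1cc(OC)c(OC)c(OC)c1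
F16 | step 7 | 4-hydroxy-6-[(3,4,5-trimethoxyphenoxy)methyl]-2H-pyran-2-one | COc1cc(OCC2=CC(O)=CC(=O)O2)cc(OC)c1OC
F17 | step 10 | 4-chloro-6-(hydroxymethyl)-2H-pyran-2-one | OCC1=CC(Cl)=CC(=O)O1
F18 | step 10 | 4-{2,6-dimethoxy-4-[(4-methoxy-2-oxo-2H-pyran-6-yl)methoxy]phenoxy}-6-(hydroxymethyl)-2H-pyran-2-one | OCC1=CC(Oc2c(OC)cc(OCC3=CC(OC)=CC(=O)O3)cc2OC)=CC(=O)O1
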